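**Plan**
1. Retrosynthetic cuts, in order: the C6–allyl bond of ring A; the ketal O–CH3, traced back to O–CH2–CO2H (one C–C bond); the C4–O bond to ring B; and last the C4–O(acyl) bond of a spiro 1,3-dioxolan-4-one. The last cut leads to an achiral 4-alkoxyphenol made from vanillin.
2. Enabling feature: C4 of ring A is a ketal carbon para to the C1 oxygen and bears two unlike oxygens. The oxygen that ends as OCH3 can carry a CH2CO2H arm whose carboxyl oxygen reaches C4 through a five-membered ring. The C3 methoxy group makes the two halves of the dienone unlike, so C4 becomes stereogenic on closure.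
3. Forward order: one oxidative dearomatization turns the arene into ring A and closes the spiro lactone; C5=C6 is saturated; ring B (an aromatic Claisen product) is joined at C4 as the lactone opens; CO2 is removed to leave OCH3; the allyl chain is joined at C6 last.
4. Stereochemistry: C4 (R) comes from the chiral aryl iodide catalyst and is carried through the C–O exchange by double inversion. C6 (R) comes from C4, because the allyl halide approaches the dienolate anti to the aryloxy group.

Key step: step 4

Assumption: the sense of induction of the chiral aryl iodide on this substrate cannot be predicted from existing models, so the route is written for the catalyst antipode that gives the (5R) spiro lactone; both antipodes are equally accessible.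

**Step 1**
Reactants: 1 vanillin; 2 ethyl bromoacetate
Product: 3 ethyl 2-(4-formyl-2-methoxyphenoxy)acetate
Conditions: K2CO3, DMF, rt to 50 °C
Reagents that add atoms: none
Why: Williamson ether synthesis, in which the phenoxide of vanillin displaces bromide from the activated primary α-bromo ester while the aldehyde and the ester are inert to K2CO3.

**Step 2**
Reactants: 3 ethyl 2-(4-formyl-2-methoxyphenoxy)acetate
Product: 4 ethyl 2-[4-(formyloxy)-2-methoxyphenoxy]acetate
Conditions: mCPBA, CH2Cl2, 0 °C to rt
Reagents that add atoms: mCPBA (3-chloroperoxybenzoic acid), O=C(OO)c1cccc(Cl)c1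
Why: Baeyer–Villiger oxidation (peracid variant of the Dakin reaction), in which the electron-rich aryl group migrates in preference to hydride in the Criegee adduct, giving the aryl formate and leaving the ester and ethers untouched.

**Step 3**
Reactants: 4 ethyl 2-[4-(formyloxy)-2-methoxyphenoxy]acetate
Product: 5 2-(4-hydroxy-2-methoxyphenoxy)acetic acid
Conditions: LiOH, THF/H2O, argon, 0 °C to rt; then 1 M HCl
Reagents that add atoms: lithium hydroxide, [Li+].[OH-]
Why: Saponification cleaves the labile aryl formate and the ethyl ester in one operation, and exclusion of air protects the electron-rich phenolate until acidification.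

**Step 4**
Reactants: 5 2-(4-hydroxy-2-methoxyphenoxy)acetic acid
Product: 6 (5R)-6-methoxy-1,4-dioxaspiro[4.5]deca-6,9-diene-2,8-dione
Conditions: C2-symmetric 2-iodo-1,3-bis{[1-(2,4,6-trimethylbenzamido)propan-2-yl]oxy}benzene (10 mol %, antipode chosen to give (5R)-6), dried mCPBA (1.2 equiv), CH2Cl2/HFIP, −20 °C
Reagents that add atoms: none
Why: Proposed new method: mCPBA oxidizes the aryl iodide to a chiral trivalent iodine species that exchanges a ligand for the phenol oxygen of 5, and as the aryl iodide departs, positive charge develops at C4 (para to that oxygen and stabilized by the ether oxygen), where the tethered carboxyl oxygen attacks. The only ring formed, the 1,3-dioxolan-4-one, closes in a 5-exo-trig mode on C4 and creates the C4–O(acyl) bond. The closest known reactions are the catalytic enantioselective oxidative spirolactonization of naphthols and phenols bearing carboxylic acid tethers at the ortho position, the enantioselective hydrative para-dearomatization of phenols with chiral aryl iodides, and the racemic oxidation of 4-hydroxyphenoxyacetic acids to this spiro ring system with achiral trivalent iodine reagents. C4 is stereogenic because the C3 methoxy group makes the two dienone arms different, and its configuration is controlled by the catalyst alone, whose hydrogen-bonded amide arms should fold over one face of the iodine-bound phenol so that the carboxyl group swings in from the open face. The step needs ipso-para rather than ortho attack and internal rather than external capture, and both are secured by the two-atom tether, which can reach only C4, and by the dry, weakly nucleophilic medium.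

**Step 5**
Reactants: 6 (5R)-6-methoxy-1,4-dioxaspiro[4.5]deca-6,9-diene-2,8-dione
Product: 7 (5R)-6-methoxy-1,4-dioxaspiro[4.5]dec-6-ene-2,8-dione
Conditions: H2 (1 atm), RhCl(PPh3)3 (5 mol %), benzene, rt
Reagents that add atoms: none
Why: Homogeneous hydrogenation with RhCl(PPh3)3 is very sensitive to alkene substitution and, as with steroidal 1,4-dien-3-ones, should saturate only the cis-disubstituted C5=C6 bond and spare the trisubstituted methoxy-bearing C2=C3 bond, while the neutral medium leaves the acyloxy ketal and C4 untouched.

**Step 6**
Reactants: 8 3,4-dimethoxyphenol; 9 allyl bromide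
Product: 10 4-(allyloxy)-1,2-dimethoxybenzene
Conditions: K2CO3, acetone, reflux
Reagents that add atoms: none
Why: Williamson ether synthesis of a phenoxide with a reactive allylic halide, which gives O-alkylation under carbonate conditions in a polar aprotic solvent.

**Step 7**
Reactants: 10 4-(allyloxy)-1,2-dimethoxybenzene
Product: 11 2-allyl-4,5-dimethoxyphenol
Conditions: N,N-diethylaniline, 200 °C
Reagents that add atoms: none
Why: Aromatic Claisen rearrangement, in which the [3,3] shift should go mainly to the open ortho carbon para to a methoxy group rather than to the carbon flanked by two oxygens, and tautomerization restores the phenol.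

**Step 8**
Reactants: 7 (5R)-6-methoxy-1,4-dioxaspiro[4.5]dec-6-ene-2,8-dione; 11 2-allyl-4,5-dimethoxyphenol
Product: 12 2-{[(1R)-1-(2-allyl-4,5-dimethoxyphenoxy)-2-methoxy-4-oxocyclohex-2-en-1-yl]oxy}acetic acid
Conditions: Pd(PPh3)4 (5 mol %), i-Pr2NEt (1.1 equiv), THF, 0 °C to rt; cold aq. citric acid work-up
Reagents that add atoms: none
Why: Proposed new method: with C5–C6 saturated, the lactone oxygen of 7 is the leaving group of a γ-acyloxy enone on a carbon that also bears an alkoxy group, so zerovalent palladium should ionize it from the face opposite the carboxylate to give a cyclic alkoxy-substituted allyl complex (C4–C3–C2) that cannot change face. The phenol then attacks the oxygen-bearing terminus C4 opposite the metal (double inversion, net retention at C4), while the amine holds the released acid as its carboxylate so that re-closure is uphill. The closest known reactions are the stereoretentive palladium-catalysed glycosylation of 6-acyloxy-2H-pyran-3(6H)-ones with alcohols and phenols and the allylic substitution of geminal dicarboxylates, neither of which has been shown at a fully substituted ketal carbon.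

**Step 9**
Reactants: 12 2-{[(1R)-1-(2-allyl-4,5-dimethoxyphenoxy)-2-methoxy-4-oxocyclohex-2-en-1-yl]oxy}acetic acid
Product: 14 (4R)-4-(2-allyl-4,5-dimethoxyphenoxy)-3,4-dimethoxycyclohex-2-en-1-one, via thiohydroxamate ester 13 (not isolated)
Conditions: 1-hydroxypyridine-2(1H)-thione, DCC, DMAP (cat.), CH2Cl2, 0 °C, dark; then t-BuSH, hν (tungsten lamp), 10 °C
Reagents that add atoms: none
Why: Barton reductive decarboxylation, in which photolysis of the thiohydroxamate ester releases CO2 and a nucleophilic alkoxymethyl radical that the polarity-matched thiol quenches quickly to O–CH3; the radical centre is not C4, so the stereocentre is untouched, and closure onto the ring B allyl group (eight-membered) or the enone (5-endo) is too slow to compete.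

**Step 10**
Reactants: 14 (4R)-4-(2-allyl-4,5-dimethoxyphenoxy)-3,4-dimethoxycyclohex-2-en-1-one; 9 allyl bromide
Product: 16 (4R,6R)-6-allyl-4-(2-allyl-4,5-dimethoxyphenoxy)-3,4-dimethoxycyclohex-2-en-1-one, via lithium dienolate 15 (not isolated)
Conditions: LiN(i-Pr)2 (1.05 equiv), THF, −78 °C; then 9, DMPU, −78 to −40 °C; aq. NH4Cl
Reagents that add atoms: none
Why: α′-Alkylation of a vinylogous ester enolate (Stork–Danheiser type), in which C6 carries the only acidic hydrogens and allyl bromide should approach the flat cross-conjugated dienolate from the face opposite the bulky aryloxy group on C4, placing the allyl group trans to OAr and cis to OCH3, i.e. (6R); this epimer (equatorial allyl, axial aryloxy away from the C3 methoxy group) should also be the more stable one, so incidental equilibration does no harm.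

**Compound list**
1 | vanillin (4-hydroxy-3-methoxybenzaldehyde) | COc1cc(C=O)ccc1O | starting material
2 | ethyl bromoacetate | CCOC(=O)CBr | starting material
3 | ethyl 2-(4-formyl-2-methoxyphenoxy)acetate | CCOC(=O)COc1ccc(C=O)cc1OC | intermediate
4 | ethyl 2-[4-(formyloxy)-2-methoxyphenoxy]acetate | CCOC(=O)COc1ccc(OC=O)cc1OC | intermediate
5 | 2-(4-hydroxy-2-methoxyphenoxy)acetic acid | COc1cc(O)ccc1OCC(=O)O | intermediate
6 | (5R)-6-methoxy-1,4-dioxaspiro[4.5]deca-6,9-diene-2,8-dione | O=C1CO[C@@]2(O1)C=CC(=O)C=C2OC | intermediate
7 | (5R)-6-methoxy-1,4-dioxaspiro[4.5]dec-6-ene-2,8-dione | O=C1CO[C@@]2(O1)CCC(=O)C=C2OC | intermediate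
8 | 3,4-dimethoxyphenol | COc1ccc(O)cc1OC | starting material
9 | allyl bromide | C=CCBr | starting material
10 | 4-(allyloxy)-1,2-dimethoxybenzene | C=CCOc1ccc(OC)c(OC)c1 | intermediate
11 | 2-allyl-4,5-dimethoxyphenol | C=CCc1cc(OC)c(OC)cc1O | intermediate
12 | 2-{[(1R)-1-(2-allyl-4,5-dimethoxyphenoxy)-2-methoxy-4-oxocyclohex-2-en-1-yl]oxy}acetic acid | C=CCc1cc(OC)c(OC)cc1O[C@]1(OCC(=O)O)CCC(=O)C=C1OC | intermediate
13 | 2-thioxopyridin-1(2H)-yl ester of acid 12 (thiohydroxamate ester, not isolated) | C=CCc1cc(OC)c(OC)cc1O[C@]1(OCC(=O)On2ccccc2=S)CCC(=O)C=C1OC | intermediate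
14 | (4R)-4-(2-allyl-4,5-dimethoxyphenoxy)-3,4-dimethoxycyclohex-2-en-1-one | C=CCc1cc(OC)c(OC)cc1O[C@]1(OC)CCC(=O)C=C1OC | intermediate
15 | lithium (4R)-4-(2-allyl-4,5-dimethoxyphenoxy)-4,5-dimethoxycyclohexa-1,5-dien-1-olate (dienolate of 14, not isolated) | C=CCc1cc(OC)c(OC)cc1O[C@]1(OC)CC=C([O-])C=C1OC.[Li+] | intermediate
16 | (4R,6R)-6-allyl-4-(2-allyl-4,5-dimethoxyphenoxy)-3,4-dimethoxycyclohex-2-en-1-one (CNP0352100.3) | C=CCc1cc(OC)c(OC)cc1O[C@]1(OC)C[C@@H](CC=C)C(=O)C=C1OC | target

**Step count**
Total steps: 10. Longest linear sequence: 8 (steps 1–5 and 8–10, from vanillin). Steps 6 and 7 form the two-step side branch to ring B.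

**Steps most likely to fail**

1. Step 4.
   - What may go wrong: enantioface discrimination may be insufficient, because the chiral iodine centre is bound at the C1 oxygen, on the far side of the ring from C4. Adventitious water may also hydrolyse the ketal carbon.
   - Fallback (known chemistry): from 5, oxidation with achiral PhI(OAc)2 in MeCN gives racemic 6-methoxy-1,4-dioxaspiro[4.5]deca-6,9-diene-2,8-dione F1. Its enantiomers are separated by preparative chromatography on a polysaccharide-based chiral stationary phase.
   - Return: the (5R) enantiomer is 6, where the route is rejoined. The configuration at C4 then comes from resolution instead of catalysis.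

2. Step 8.
   - What may go wrong: the allyl–palladium intermediate may lose a C5 hydrogen and aromatize. The phenolate may attack the lactone carbonyl instead of C4. Configuration may erode through attack of a second zerovalent palladium on the allyl complex.
   - Fallback (known chemistry): from 7 and 11, BF3·OEt2 in CH2Cl2 at −78 °C opens the dioxolanone at the ketal carbon through the oxocarbenium ion. This is the Lewis acid opening of 1,3-dioxolan-4-ones, the same reaction type as Helferich aryl glycoside formation from anomeric esters. The planar cation loses the C4 information, so the product is racemic 2-{[1-(2-allyl-4,5-dimethoxyphenoxy)-2-methoxy-4-oxocyclohex-2-en-1-yl]oxy}acetic acid F2.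
   - Return: classical resolution by crystallization of the 1-phenylethylammonium salt of the (1R) acid F3, followed by mild acidification, gives 12. The amine is used as the pure enantiomer whose salt with the (1R) acid crystallizes.

3. Step 10.
   - What may go wrong: the base may induce loss of the aryloxy group with aromatization, double alkylation may occur, or facial selectivity at C6 may be poor.
   - Fallback: the allyl group is introduced before the aryloxy group is present, and C6 is left to thermodynamic control. From 6, LiBH(s-Bu)3 in THF at −78 °C adds hydride to C5 of the unsubstituted enone arm (trialkylborohydride conjugate reduction–alkylation of cyclohexenones). This gives lithium (5R)-6-methoxy-2-oxo-1,4-dioxaspiro[4.5]deca-6,8-dien-8-olate F4, which is trapped in the same flask by 9. The product is (5R)-9-allyl-6-methoxy-1,4-dioxaspiro[4.5]dec-6-ene-2,8-dione F5, a mixture at the allyl-bearing carbon.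
   - The conditions of step 8 with 11 then give 2-{[(1R)-5-allyl-1-(2-allyl-4,5-dimethoxyphenoxy)-2-methoxy-4-oxocyclohex-2-en-1-yl]oxy}acetic acid F6. The conditions of step 9 lead, through its 2-thioxopyridin-1(2H)-yl ester F7, to 16 together with the (4R,6S) epimer F8.
   - Return: DBU in toluene equilibrates F8 through the dienolate toward 16, with chromatographic recycling of what remains, so the route is rejoined at 16.

**Further compounds**
F1 | step 4 | racemic 6-methoxy-1,4-dioxaspiro[4.5]deca-6,9-diene-2,8-dione | O=C1COC2(O1)C=CC(=O)C=C2OC
F2 | step 8 | racemic 2-{[1-(2-allyl-4,5-dimethoxyphenoxy)-2-methoxy-4-oxocyclohex-2-en-1-yl]oxy}acetic acid | C=CCc1cc(OC)c(OC)cc1OC1(OCC(=O)O)CCC(=O)C=C1OC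
F3 | step 8 | 1-phenylethylammonium salt of the (1R) acid (hand of the amine not drawn) | C=CCc1cc(OC)c(OC)cc1O[C@]1(OCC(=O)[O-])CCC(=O)C=C1OC.CC([NH3+])c1ccccc1
F4 | step 10 | lithium (5R)-6-methoxy-2-oxo-1,4-dioxaspiro[4.5]deca-6,8-dien-8-olate | O=C1CO[C@@]2(O1)CC=C([O-])C=C2OC.[Li+]
F5 | step 10 | (5R)-9-allyl-6-methoxy-1,4-dioxaspiro[4.5]dec-6-ene-2,8-dione, both C9 epimers | O=C1CO[C@@]2(O1)CC(CC=C)C(=O)C=C2OC
F6 | step 10 | 2-{[(1R)-5-allyl-1-(2-allyl-4,5-dimethoxyphenoxy)-2-methoxy-4-oxocyclohex-2-en-1-yl]oxy}acetic acid, both C5 epimers | C=CCc1cc(OC)c(OC)cc1O[C@]1(OCC(=O)O)CC(CC=C)C(=O)C=C1OC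
F7 | step 10 | 2-thioxopyridin-1(2H)-yl ester of F6 | C=CCc1cc(OC)c(OC)cc1O[C@]1(OCC(=O)On2ccccc2=S)CC(CC=C)C(=O)C=C1OC
F8 | step 10 | (4R,6S)-6-allyl-4-(2-allyl-4,5-dimethoxyphenoxy)-3,4-dimethoxycyclohex-2-en-1-one | C=CCc1cc(OC)c(OC)cc1O[C@]1(OC)C[C@H](CC=C)C(=O)C=C1OC
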